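The route rests on reading the cis-2-aryl-3-(hydroxymethyl)-2,3-dihydrobenzofuran (ring atoms O1, C2, C3, C3a, C7a) as a ring-contracted chroman-4-one. The C3–C3a bond arises when aryl carbon C4a of a flavanone moves from C4 to C3, and the expelled C4 carbonyl ends up as the exocyclic CH2OH carbon. A photochemical Wolff rearrangement of an enantiopure 3-diazoflavanone in methanol achieves this in one operation and delivers the cis ester. Its precursor is 6-bromo-8-methoxy-3-diazoflavanone bearing an O-benzylguaiacyl group at C2. The bromide later becomes the aldehyde on which the oxolane is built by a Prins–pinacol annulation.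

Key step: step 5

Remark: the diazo ketone made from the (2R)-flavanone is (2S) by the CIP rules, because C3 outranks the aryl group once it carries N2; the spatial arrangement at C2 is unchanged.
Remark: oxolane positions are numbered O1, C2 (benzofuranyl), C3 (CH2O), C4 (acetyl or O), C5 (arylmethyl) throughout. In step 3 the diene antipode is assumed to be the one that gives 2R; otherwise its mirror image is used.

Step 1
Reactants: 1 1-(2-hydroxy-3-methoxyphenyl)ethanone
Product: 2 1-(5-bromo-2-hydroxy-3-methoxyphenyl)ethanone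
Conditions: NBS (1.05 equiv), MeCN, 0 °C → rt
Reagents that add atoms: N-bromosuccinimide, O=C1CCC(=O)N1Br
Why: Electrophilic aromatic bromination; the free phenol directs para (C5) because both of its ortho positions are blocked by the acetyl and methoxy groups.

Step 2
Reactants: 2 1-(5-bromo-2-hydroxy-3-methoxyphenyl)ethanone
Product: 4 6-bromo-8-methoxy-4H-chromen-4-one, via enaminone 3 (not isolated)
Conditions: Me2NCH(OMe)2, toluene, 100 °C; then conc. HCl, CH2Cl2, 40 °C
Reagents that add atoms: N,N-dimethylformamide dimethyl acetal, COC(OC)N(C)C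
Why: Enaminone formation at the acetyl methyl group, then acid-promoted conjugate addition of the phenol and loss of dimethylamine (enaminone route to chromones), closes the pyranone ring.

Step 3
Reactants: 4 6-bromo-8-methoxy-4H-chromen-4-one; 5 [4-(benzyloxy)-3-methoxyphenyl]boronic acid (2 equiv)
Product: 6 (2R)-2-[4-(benzyloxy)-3-methoxyphenyl]-6-bromo-8-methoxychroman-4-one
Conditions: [RhCl(C2H4)2]2 (2.5 mol%), (R,R)-2,5-diphenylbicyclo[2.2.2]octa-2,5-diene (5.5 mol%), KOH (10 mol%), toluene/H2O 10:1, 40 °C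
Reagents that add atoms: none
Why: Hayashi–Miyaura asymmetric 1,4-addition: the arylrhodium–diene complex adds to C2 of the chromone and the chiral diene fixes the enantioface so that C2 should become R, while the C–Br bond is inert to monovalent rhodium under these conditions.

Step 4
Reactants: 6 (2R)-2-[4-(benzyloxy)-3-methoxyphenyl]-6-bromo-8-methoxychroman-4-one
Product: 8 (2S)-2-[4-(benzyloxy)-3-methoxyphenyl]-6-bromo-3-diazo-8-methoxychroman-4-one, via trifluoroacetyl ketone 7 (not isolated)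
Conditions: LiN(SiMe3)2 (1.1 equiv), THF, −78 °C; CF3CO2CH2CF3, −78 °C; cold aq. HCl work-up; then MsN3, Et3N, H2O (1 equiv), MeCN, 0 °C
Reagents that add atoms: methanesulfonyl azide, CS(=O)(=O)N=[N+]=[N-]; 2,2,2-trifluoroethyl trifluoroacetate, O=C(OCC(F)(F)F)C(F)(F)F (atoms present only in intermediate 7)
Why: Detrifluoroacetylative diazo transfer (a Regitz-type reaction): the kinetic lithium enolate is acylated at C3 at −78 °C and the 1,3-diketone takes N2 from the sulfonyl azide with loss of the trifluoroacetyl group, while C2 is untouched because the enolate is never warmed and the stabilised diketonate should not expel the aryloxide.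

Step 5
Reactants: 8 (2S)-2-[4-(benzyloxy)-3-methoxyphenyl]-6-bromo-3-diazo-8-methoxychroman-4-one
Product: 10 methyl (2R,3S)-2-[4-(benzyloxy)-3-methoxyphenyl]-5-bromo-7-methoxy-2,3-dihydro-1-benzofuran-3-carboxylate, via ketene 9 (not isolated)
Conditions: hν (365 nm LEDs, flow), MeOH/THF 9:1, 0.01 M, degassed, 0 °C
Reagents that add atoms: methanol, CO
Why: Proposed new method: excitation of the diazo ketone, which the ring locks in the s-Z geometry, should expel N2 with concerted 1,2-shift of aryl carbon C4a from C4 to C3 (Wolff rearrangement) to give ketene 9, which adds methanol to an ester enol that tautomerises to 10; the closest known reaction type is the photochemical Wolff ring contraction of cyclic α-diazo ketones such as 2-diazo-1-tetralones and 3-diazochromane-2,4-diones in alcohols. The dihydrofuran ring (O1–C2–C3–C3a–C7a) is closed by ring contraction, that is by forming the C3–C3a bond in a suprafacial 1,2-shift, and not by a cyclisation, so no ring-closure rule is at issue. C2 is carried over from the flavanone because no bond to it is broken, and the new C3 centre is set by kinetic protonation of the planar ester enol on the face away from the C2 aryl group, which leaves the ester cis to that aryl group (2R,3S). The step needs the aryl shift to beat 1,2-hydride shift of the activated C2–H to a free carbene, which would give the flavone; the enforced s-Z geometry, direct singlet excitation without metal, heat or sensitiser, and the electron-rich migrating carbon ortho to O1 favour the concerted path. Light of 365 nm is absorbed by the diazo chromophore but not by the C–Br bond, and neutral cold methanol followed at once by step 6 should keep the contra-thermodynamic cis ester from epimerising.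

Step 6
Reactants: 10 methyl (2R,3S)-2-[4-(benzyloxy)-3-methoxyphenyl]-5-bromo-7-methoxy-2,3-dihydro-1-benzofuran-3-carboxylate
Product: 11 [(2R,3R)-2-[4-(benzyloxy)-3-methoxyphenyl]-5-bromo-7-methoxy-2,3-dihydro-1-benzofuran-3-yl]methanol
Conditions: i-Bu2AlH (3 equiv), CH2Cl2, −78 → −40 °C; aq. potassium sodium tartrate
Reagents that add atoms: none
Why: Hydride reduction of the ester to the primary alcohol under non-basic, cold conditions, so the labile cis C3 centre is not enolised and thereafter can no longer epimerise.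

Step 7
Reactants: 11 [(2R,3R)-2-[4-(benzyloxy)-3-methoxyphenyl]-5-bromo-7-methoxy-2,3-dihydro-1-benzofuran-3-yl]methanol
Product: 12 triisopropylsilyl ether of 11
Conditions: i-Pr3SiCl, imidazole, DMF, rt
Reagents that add atoms: chlorotriisopropylsilane, CC(C)[Si](Cl)(C(C)C)C(C)C
Why: Imidazole-mediated silylation of a primary alcohol; the bulky silyl ether tolerates the organolithium, Lewis acid and peracid steps that follow.

Step 8
Reactants: 12 triisopropylsilyl ether of 11
Product: 14 (2R,3R)-2-[4-(benzyloxy)-3-methoxyphenyl]-7-methoxy-3-{[(triisopropylsilyl)oxy]methyl}-2,3-dihydro-1-benzofuran-5-carbaldehyde, via aryllithium 13 (not isolated)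
Conditions: n-BuLi (1.1 equiv), THF, −78 °C, 10 min; DMF, −78 → 0 °C; aq. NH4Cl
Reagents that add atoms: N,N-dimethylformamide, CN(C)C=O; n-butyllithium, [Li]CCCC (lithium present only in intermediate 13)
Why: Bromine–lithium exchange, faster at −78 °C than any deprotonation, followed by formylation of the aryllithium with DMF (Bouveault aldehyde synthesis).

Step 9
Reactants: 15 1-(benzyloxy)-4-bromo-2-methoxybenzene; 16 methyl (2S)-oxirane-2-carboxylate
Product: 18 methyl (2S)-3-[4-(benzyloxy)-3-methoxyphenyl]-2-hydroxypropanoate, via Grignard reagent 17 (not isolated)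
Conditions: Mg, THF, rt; CuI (10 mol%), then 16, −40 → −20 °C; aq. NH4Cl
Reagents that add atoms: magnesium, [Mg] (present only in intermediate 17)
Why: Copper-catalysed Grignard opening of the epoxide at its unsubstituted CH2 (SN2), which leaves the stereocentre of the glycidate untouched (S retained).

Step 10
Reactants: 18 methyl (2S)-3-[4-(benzyloxy)-3-methoxyphenyl]-2-hydroxypropanoate
Product: 20 (3S)-4-[4-(benzyloxy)-3-methoxyphenyl]-3-hydroxybutan-2-one, via Weinreb amide 19 (not isolated)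
Conditions: MeNHOMe·HCl, i-PrMgCl, THF, −20 °C; then MeMgBr, −20 → 0 °C; aq. NH4Cl
Reagents that add atoms: methylmagnesium bromide, C[Mg]Br; N,O-dimethylhydroxylamine hydrochloride, CNOC.Cl (atoms present only in intermediate 19)
Why: One-pot Weinreb ketone synthesis: the magnesium amide converts the ester into the N-methoxy-N-methylamide, whose chelated adduct with MeMgBr stops at the ketone, and the carbinol centre is shielded from enolisation as its magnesium alkoxide.

Step 11
Reactants: 20 (3S)-4-[4-(benzyloxy)-3-methoxyphenyl]-3-hydroxybutan-2-one; 21 triisopropyl(prop-2-yn-1-yloxy)silane (2.5 equiv)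
Product: 23 (2S,3RS)-1-[4-(benzyloxy)-3-methoxyphenyl]-3-methyl-6-[(triisopropylsilyl)oxy]hex-4-yne-2,3-diol, via lithium acetylide 22 (not isolated)
Conditions: n-BuLi (2.4 equiv), THF, −78 °C; add 20, −78 → −20 °C; aq. NH4Cl
Reagents that add atoms: n-butyllithium, [Li]CCCC (lithium present only in intermediate 22)
Why: 1,2-Addition of a lithium acetylide to the ketone after the first equivalent has deprotonated the hydroxyl; the tertiary carbinol forms as both epimers, which does not matter because this carbon becomes the acetyl carbonyl in step 13.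

Step 12
Reactants: 23 (2S,3RS)-1-[4-(benzyloxy)-3-methoxyphenyl]-3-methyl-6-[(triisopropylsilyl)oxy]hex-4-yne-2,3-diol
Product: 24 (2S,3RS,4E)-1-[4-(benzyloxy)-3-methoxyphenyl]-3-methyl-6-[(triisopropylsilyl)oxy]hex-4-ene-2,3-diol
Conditions: NaAlH2(OCH2CH2OMe)2 (3.5 equiv), THF, 0 °C → rt; aq. potassium sodium tartrate
Reagents that add atoms: none
Why: Alkoxide-directed trans-hydroalumination of the propargylic alcohol and protonolysis of the vinylalane should give the E alkene only.

Step 13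
Reactants: 14 (2R,3R)-2-[4-(benzyloxy)-3-methoxyphenyl]-7-methoxy-3-{[(triisopropylsilyl)oxy]methyl}-2,3-dihydro-1-benzofuran-5-carbaldehyde; 24 (2S,3RS,4E)-1-[4-(benzyloxy)-3-methoxyphenyl]-3-methyl-6-[(triisopropylsilyl)oxy]hex-4-ene-2,3-diol (1.2 equiv)
Product: 26 (2S,3R,4S,5S)-4-acetyl oxolane bearing the benzofuranyl group at C2 and CH2OSi(i-Pr)3 at C3 and the arylmethyl group at C5, via dioxolane acetal 25 (not isolated)
Conditions: BF3·OEt2 (2.5 equiv), MgSO4, CH2Cl2, −55 → −20 °C; aq. NaHCO3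
Reagents that add atoms: none
Why: Prins–pinacol condensation–rearrangement: the secondary hydroxyl and the aldehyde give an aryl-stabilised oxocarbenium ion, the E alkene attacks it through a chair transition state with the benzofuranyl, arylmethyl and CH2OSi groups equatorial, and pinacol shift of the ring C–C bond contracts the oxanyl cation to the oxolane while the tertiary carbinol becomes the acetyl group, so the S centre from the glycidate (C5) sets C2, C3 and C4 (2,5-cis, 4,5-cis, C3 trans to both neighbours).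

Step 14
Reactants: 26 (2S,3R,4S,5S)-4-acetyl oxolane
Product: 27 (2S,3R,4S,5S)-4-acetoxy oxolane (same substituents as 26, OAc in place of acetyl)
Conditions: m-CPBA (3 equiv), NaHCO3, CH2Cl2, 0 °C → rt
Reagents that add atoms: 3-chloroperoxybenzoic acid, OOC(=O)c1cccc(Cl)c1
Why: Baeyer–Villiger oxidation: the secondary ring carbon migrates in preference to methyl and with retention, so the acetyl group becomes the C4 acetate of the same configuration.

Step 15
Reactants: 27 (2S,3R,4S,5S)-4-acetoxy oxolane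
Product: 29 O,O'-dibenzyl ether of the target (two phenols benzylated and three hydroxyls free), via diol acetate 28 (not isolated)
Conditions: Bu4NF (3 equiv), THF, 0 °C → rt; then K2CO3, MeOH, rt
Reagents that add atoms: none
Why: Fluoride-mediated cleavage of both silyl ethers followed by carbonate-catalysed transesterification of the acetate, neither of which touches the benzyl ethers or any stereocentre.

Step 16
Reactants: 29 O,O'-dibenzyl ether of the target
Product: 30 (2S,3S,4S,5S)-2-[(4-hydroxy-3-methoxyphenyl)methyl]-5-[(2R,3R)-2-(4-hydroxy-3-methoxyphenyl)-3-(hydroxymethyl)-7-methoxy-2,3-dihydro-1-benzofuran-5-yl]-4-(hydroxymethyl)oxolan-3-ol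
Conditions: H2 (1 atm), Pd/C (10%), EtOAc/MeOH, rt, stopped at full conversion
Reagents that add atoms: none
Why: Catalytic hydrogenolysis of the two aryl benzyl ethers, which under neutral conditions at 1 atm should be much faster than cleavage of the cyclic benzylic C–O bonds.

Compound list
1 | 1-(2-hydroxy-3-methoxyphenyl)ethanone | CC(=O)c1cccc(OC)c1O | starting material
2 | 1-(5-bromo-2-hydroxy-3-methoxyphenyl)ethanone | CC(=O)c1cc(Br)cc(OC)c1O | intermediate
3 | (E)-1-(5-bromo-2-hydroxy-3-methoxyphenyl)-3-(dimethylamino)prop-2-en-1-one | CN(C)/C=C/C(=O)c1cc(Br)cc(OC)c1O | intermediate (not isolated)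
4 | 6-bromo-8-methoxy-4H-chromen-4-one | O=c1ccoc2c(OC)cc(Br)cc12 | intermediate
5 | [4-(benzyloxy)-3-methoxyphenyl]boronic acid | COc1cc(B(O)O)ccc1OCc1ccccc1 | starting material
6 | (2R)-2-[4-(benzyloxy)-3-methoxyphenyl]-6-bromo-8-methoxychroman-4-one | O=C1C[C@H](c2ccc(OCc3ccccc3)c(OC)c2)Oc2c(OC)cc(Br)cc12 | intermediate
7 | (2R)-2-[4-(benzyloxy)-3-methoxyphenyl]-6-bromo-8-methoxy-3-(trifluoroacetyl)chroman-4-one (C3 epimers, largely enolised) | O=C1C(C(=O)C(F)(F)F)[C@H](c2ccc(OCc3ccccc3)c(OC)c2)Oc2c(OC)cc(Br)cc12 | intermediate (not isolated)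
8 | (2S)-2-[4-(benzyloxy)-3-methoxyphenyl]-6-bromo-3-diazo-8-methoxychroman-4-one | O=C1C(=[N+]=[N-])[C@H](c2ccc(OCc3ccccc3)c(OC)c2)Oc2c(OC)cc(Br)cc12 | intermediate
9 | (2S)-2-[4-(benzyloxy)-3-methoxyphenyl]-5-bromo-7-methoxy-3-(oxomethylidene)-2,3-dihydro-1-benzofuran (ketene) | O=C=C1c2cc(Br)cc(OC)c2O[C@H]1c1ccc(OCc2ccccc2)c(OC)c1 | intermediate (not isolated)
10 | methyl (2R,3S)-2-[4-(benzyloxy)-3-methoxyphenyl]-5-bromo-7-methoxy-2,3-dihydro-1-benzofuran-3-carboxylate (2,3-cis) | Brc1cc(OC)c2c(c1)[C@H](C(=O)OC)[C@H](c1ccc(OCc3ccccc3)c(OC)c1)O2 | intermediate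
11 | [(2R,3R)-2-[4-(benzyloxy)-3-methoxyphenyl]-5-bromo-7-methoxy-2,3-dihydro-1-benzofuran-3-yl]methanol (2,3-cis) | Brc1cc(OC)c2c(c1)[C@H](CO)[C@H](c1ccc(OCc3ccccc3)c(OC)c1)O2 | intermediate
12 | {[(2R,3R)-2-[4-(benzyloxy)-3-methoxyphenyl]-5-bromo-7-methoxy-2,3-dihydro-1-benzofuran-3-yl]methoxy}triisopropylsilane | Brc1cc(OC)c2c(c1)[C@H](CO[Si](C(C)C)(C(C)C)C(C)C)[C@H](c1ccc(OCc3ccccc3)c(OC)c1)O2 | intermediate
13 | 5-lithio derivative of 12 (lithium in place of bromine) | [Li]c1cc(OC)c2c(c1)[C@H](CO[Si](C(C)C)(C(C)C)C(C)C)[C@H](c1ccc(OCc3ccccc3)c(OC)c1)O2 | intermediate (not isolated)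
14 | (2R,3R)-2-[4-(benzyloxy)-3-methoxyphenyl]-7-methoxy-3-{[(triisopropylsilyl)oxy]methyl}-2,3-dihydro-1-benzofuran-5-carbaldehyde | O=Cc1cc(OC)c2c(c1)[C@H](CO[Si](C(C)C)(C(C)C)C(C)C)[C@H](c1ccc(OCc3ccccc3)c(OC)c1)O2 | intermediate
15 | 1-(benzyloxy)-4-bromo-2-methoxybenzene | COc1cc(Br)ccc1OCc1ccccc1 | starting material
16 | methyl (2S)-oxirane-2-carboxylate (methyl (S)-glycidate) | COC(=O)[C@@H]1CO1 | starting material
17 | [4-(benzyloxy)-3-methoxyphenyl]magnesium bromide | COc1cc([Mg]Br)ccc1OCc1ccccc1 | intermediate (not isolated)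
18 | methyl (2S)-3-[4-(benzyloxy)-3-methoxyphenyl]-2-hydroxypropanoate | COC(=O)[C@@H](O)Cc1ccc(OCc2ccccc2)c(OC)c1 | intermediate
19 | (2S)-3-[4-(benzyloxy)-3-methoxyphenyl]-2-hydroxy-N-methoxy-N-methylpropanamide | CON(C)C(=O)[C@@H](O)Cc1ccc(OCc2ccccc2)c(OC)c1 | intermediate (not isolated)
20 | (3S)-4-[4-(benzyloxy)-3-methoxyphenyl]-3-hydroxybutan-2-one | CC(=O)[C@@H](O)Cc1ccc(OCc2ccccc2)c(OC)c1 | intermediate
21 | triisopropyl(prop-2-yn-1-yloxy)silane | C#CCO[Si](C(C)C)(C(C)C)C(C)C | starting material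
22 | lithium acetylide of 21 | [Li]C#CCO[Si](C(C)C)(C(C)C)C(C)C | intermediate (not isolated)
23 | (2S,3RS)-1-[4-(benzyloxy)-3-methoxyphenyl]-3-methyl-6-[(triisopropylsilyl)oxy]hex-4-yne-2,3-diol | CC(O)(C#CCO[Si](C(C)C)(C(C)C)C(C)C)[C@@H](O)Cc1ccc(OCc2ccccc2)c(OC)c1 | intermediate
24 | (2S,3RS,4E)-1-[4-(benzyloxy)-3-methoxyphenyl]-3-methyl-6-[(triisopropylsilyl)oxy]hex-4-ene-2,3-diol | CC(O)(/C=C/CO[Si](C(C)C)(C(C)C)C(C)C)[C@@H](O)Cc1ccc(OCc2ccccc2)c(OC)c1 | intermediate
25 | 1,3-dioxolane from 14 and 24: C2 carries the benzofuranyl group, C4 carries methyl and the (E)-3-(silyloxy)propenyl group, (5S)-C5 carries the arylmethyl group; mixture at C2 and C4 | CC(C)[Si](C(C)C)(C(C)C)OC/C=C/C1(C)OC(c2cc(OC)c3c(c2)[C@H](CO[Si](C(C)C)(C(C)C)C(C)C)[C@H](c2ccc(OCc4ccccc4)c(OC)c2)O3)O[C@H]1Cc1ccc(OCc2ccccc2)c(OC)c1 | intermediate (not isolated)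
26 | 1-[(2S,3R,4S,5S)-5-{[4-(benzyloxy)-3-methoxyphenyl]methyl}-2-[(2R,3R)-2-[4-(benzyloxy)-3-methoxyphenyl]-7-methoxy-3-{[(triisopropylsilyl)oxy]methyl}-2,3-dihydro-1-benzofuran-5-yl]-3-{[(triisopropylsilyl)oxy]methyl}oxolan-4-yl]ethanone | COc1cc(C[C@@H]2O[C@H](c3cc(OC)c4c(c3)[C@H](CO[Si](C(C)C)(C(C)C)C(C)C)[C@H](c3ccc(OCc5ccccc5)c(OC)c3)O4)[C@@H](CO[Si](C(C)C)(C(C)C)C(C)C)[C@@H]2C(C)=O)ccc1OCc1ccccc1 | intermediate
27 | (2S,3R,4S,5S)-4-acetate corresponding to 26 (OAc in place of acetyl at C4) | COc1cc(C[C@@H]2O[C@H](c3cc(OC)c4c(c3)[C@H](CO[Si](C(C)C)(C(C)C)C(C)C)[C@H](c3ccc(OCc5ccccc5)c(OC)c3)O4)[C@@H](CO[Si](C(C)C)(C(C)C)C(C)C)[C@@H]2OC(C)=O)ccc1OCc1ccccc1 | intermediate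
28 | (2S,3R,4S,5S)-4-acetate with both CH2OH groups free (desilylated 27) | COc1cc(C[C@@H]2O[C@H](c3cc(OC)c4c(c3)[C@H](CO)[C@H](c3ccc(OCc5ccccc5)c(OC)c3)O4)[C@@H](CO)[C@@H]2OC(C)=O)ccc1OCc1ccccc1 | intermediate (not isolated)
29 | (2S,3S,4S,5S)-5-{[4-(benzyloxy)-3-methoxyphenyl]methyl}-2-[(2R,3R)-2-[4-(benzyloxy)-3-methoxyphenyl]-3-(hydroxymethyl)-7-methoxy-2,3-dihydro-1-benzofuran-5-yl]-3-(hydroxymethyl)oxolan-4-ol | COc1cc(C[C@@H]2O[C@H](c3cc(OC)c4c(c3)[C@H](CO)[C@H](c3ccc(OCc5ccccc5)c(OC)c3)O4)[C@@H](CO)[C@@H]2O)ccc1OCc1ccccc1 | intermediate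
30 | (2S,3S,4S,5S)-2-[(4-hydroxy-3-methoxyphenyl)methyl]-5-[(2R,3R)-2-(4-hydroxy-3-methoxyphenyl)-3-(hydroxymethyl)-7-methoxy-2,3-dihydro-1-benzofuran-5-yl]-4-(hydroxymethyl)oxolan-3-ol | COc1cc(C[C@@H]2O[C@H](c3cc(OC)c4c(c3)[C@H](CO)[C@H](c3ccc(O)c(OC)c3)O4)[C@@H](CO)[C@@H]2O)ccc1O | target

Total steps: 16. Longest linear sequence: 12 (steps 1–8 and 13–16); steps 9–12 build the diol fragment.

Steps most likely to fail

Step 5. The excited diazo ketone may lose N2 to a free carbene whose 1,2-hydride shift from C2 gives the flavone instead of the ring-contracted ester, or the cis ester may epimerise during handling. The fallback is a dirhodium-carbene C–H insertion, a known cis-selective route to 2-aryl-2,3-dihydrobenzofuran-3-carboxylates; it sets out from 2 and returns at 10. Phenol 2 is alkylated with 4-(benzyloxy)-3-methoxybenzyl chloride (K2CO3, DMF) to the aryl benzyl ether ketone F1. Riley oxidation (SeO2, pyridine, 100 °C) gives the arylglyoxylic acid F2, which is esterified (MeI, K2CO3, DMF) to the methyl arylglyoxylate F3. Condensation with TsNHNH2 gives the tosylhydrazone F4, and Bamford–Stevens elimination (DBU, CH2Cl2) gives the aryldiazoacetate F5. Rh2(S-PTTL)4, that is dirhodium tetrakis[N-phthaloyl-(S)-tert-leucinate], or its antipode (toluene, −60 °C) then inserts the carbene into the benzylic OCH2 C–H bond to close the dihydrofuran and give 10.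

Step 13. The Lewis acid may open or epimerise the acid-labile cis-dihydrobenzofuran, the alkene with its allylic oxygen may capture the oxocarbenium ion too slowly, or the acetyl-bearing centre may epimerise. The fallback is an acyclic dianion aldol followed by cyclodehydration; it sets out from 18 and 14 and returns at 29. Lactate 18 is silylated (t-BuMe2SiCl, imidazole) to the silyl ether F7. Claisen condensation with LiCH2CO2t-Bu (THF, −78 °C) gives the β-keto ester F8, and Noyori hydrogenation (H2, RuCl2[(R)-BINAP] or its antipode, MeOH) gives the 3,4-syn β-hydroxy ester F9 under catalyst control. Its dianion (2.2 equiv LiN(i-Pr)2, THF, −78 °C) adds to aldehyde 14 anti to the alkoxide (Fráter–Seebach-type aldol) to give the aldol adduct F10. LiAlH4 reduces the ester to the triol F11, and Bu4NF removes both silyl groups to give the pentaol F12. Catalytic camphorsulfonic acid in CH2Cl2 at 0 °C then closes the oxolane by SN1 attack of the C5 hydroxyl on the benzylic cation, trans to the C3 substituent, to give 29.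

Step 4. The enolate or the trifluoroacetyl diketonate may open by retro-oxa-Michael reaction and erode the C2 configuration, or acyl transfer may be incomplete. The fallback avoids enolates altogether; it sets out from 6 and returns at 8. Acid-catalysed C-nitrosation at C3 through the enol (isoamyl nitrite, HCl, THF, 0 °C) gives the α-oximino ketone F6. Chloramine (NH2Cl from aqueous NH3 and NaOCl, THF, 0 °C) converts it to diazo ketone 8 (Forster reaction).

Further compounds
F1 | step 5 | 1-[2-{[4-(benzyloxy)-3-methoxyphenyl]methoxy}-5-bromo-3-methoxyphenyl]ethanone | CC(=O)c1cc(Br)cc(OC)c1OCc1ccc(OCc2ccccc2)c(OC)c1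
F2 | step 5 | 2-[2-{[4-(benzyloxy)-3-methoxyphenyl]methoxy}-5-bromo-3-methoxyphenyl]-2-oxoacetic acid | OC(=O)C(=O)c1cc(Br)cc(OC)c1OCc1ccc(OCc2ccccc2)c(OC)c1
F3 | step 5 | methyl 2-[2-{[4-(benzyloxy)-3-methoxyphenyl]methoxy}-5-bromo-3-methoxyphenyl]-2-oxoacetate | COC(=O)C(=O)c1cc(Br)cc(OC)c1OCc1ccc(OCc2ccccc2)c(OC)c1
F4 | step 5 | tosylhydrazone of F3 | COC(=O)C(=NNS(=O)(=O)c1ccc(C)cc1)c1cc(Br)cc(OC)c1OCc1ccc(OCc2ccccc2)c(OC)c1
F5 | step 5 | methyl 2-[2-{[4-(benzyloxy)-3-methoxyphenyl]methoxy}-5-bromo-3-methoxyphenyl]-2-diazoacetate | COC(=O)C(=[N+]=[N-])c1cc(Br)cc(OC)c1OCc1ccc(OCc2ccccc2)c(OC)c1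
F6 | step 4 | (2S)-2-[4-(benzyloxy)-3-methoxyphenyl]-6-bromo-3-(hydroxyimino)-8-methoxychroman-4-one | O=C1C(=NO)[C@H](c2ccc(OCc3ccccc3)c(OC)c2)Oc2c(OC)cc(Br)cc12
F7 | step 13 | methyl (2S)-3-[4-(benzyloxy)-3-methoxyphenyl]-2-[(tert-butyldimethylsilyl)oxy]propanoate | COC(=O)[C@@H](O[Si](C)(C)C(C)(C)C)Cc1ccc(OCc2ccccc2)c(OC)c1
F8 | step 13 | tert-butyl (4S)-5-[4-(benzyloxy)-3-methoxyphenyl]-4-[(tert-butyldimethylsilyl)oxy]-3-oxopentanoate | CC(C)(C)OC(=O)CC(=O)[C@@H](O[Si](C)(C)C(C)(C)C)Cc1ccc(OCc2ccccc2)c(OC)c1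
F9 | step 13 | tert-butyl (3S,4S)-5-[4-(benzyloxy)-3-methoxyphenyl]-4-[(tert-butyldimethylsilyl)oxy]-3-hydroxypentanoate | CC(C)(C)OC(=O)C[C@H](O)[C@@H](O[Si](C)(C)C(C)(C)C)Cc1ccc(OCc2ccccc2)c(OC)c1
F10 | step 13 | tert-butyl (2R,3S,4S)-2-[hydroxy(benzofuranyl)methyl] derivative of F9 (2,3-anti, carbinol epimers; benzofuranyl group as in 14) | COc1cc(C[C@H](O[Si](C)(C)C(C)(C)C)[C@@H](O)[C@H](C(=O)OC(C)(C)C)C(O)c2cc(OC)c3c(c2)[C@H](CO[Si](C(C)C)(C(C)C)C(C)C)[C@H](c2ccc(OCc4ccccc4)c(OC)c2)O3)ccc1OCc1ccccc1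
F11 | step 13 | triol from F10 (CH2OH in place of the tert-butyl ester, both silyl ethers retained) | COc1cc(C[C@H](O[Si](C)(C)C(C)(C)C)[C@@H](O)[C@H](CO)C(O)c2cc(OC)c3c(c2)[C@H](CO[Si](C(C)C)(C(C)C)C(C)C)[C@H](c2ccc(OCc4ccccc4)c(OC)c2)O3)ccc1OCc1ccccc1
F12 | step 13 | pentaol from F11 (both silyl ethers removed; open-chain precursor of 29) | COc1cc(C[C@H](O)[C@@H](O)[C@H](CO)C(O)c2cc(OC)c3c(c2)[C@H](CO)[C@H](c2ccc(OCc4ccccc4)c(OC)c2)O3)ccc1OCc1ccccc1
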